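(The earlier runs and the new flask stem from a simulated flask for an exercise; the scatter is artificial.)

You read these flasks at 40 h, so count how often the gas in solution has been replaced by then.

| setting | Tuesday's | noon | spring | summer | dusk |
|---|---|---|---|---|---|
| substrate | 1.1 M | 2.0 M | 1.0 M | 1.0 M | 0.30 M |
| gas | 81 mM (held) | 81 mM (held) | 81 mM (held) | 81 mM (held) | 81 mM (held) |
| temperature | 110 °C | 140 °C | 110 °C | 80 °C | 70 °C |
| remark | run made earlier |  |  |  |  |
| time |  | 40 h | 40 h | 40 h | 40 h |

Tuesday's run (percent of the substrate charged)

| time / h | product / % | substrate / % |
|---|---|---|
| 4.00 | 4 | 96 |
| 8.00 | 4 | 99 |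
| 12.0 | 7 | 90 |
| 15.0 | 10 | 91 |
| 20.0 | 16 | 88 |
| 25.0 | 19 | 84 |

(each reading ± 1.5 percentage points)

- the earlier runs were read with a standard deviation of 1.5 percentage points
- at the start none of the gas is in solution
- the earlier runs do not show what temperature does; that part of a forecast is a guess
- a reading or a percentage of product counts all its forms, free or not

- the flasks put in order of amount of product, in percent of the substrate charged, best first, at 40 h (noon / spring / summer / dusk)
- the amount of product, in percent of the substrate charged of the flask you put first, at 40 h
- the amount of product, in percent of the substrate charged of the flask you put last, at 40 h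

Tuesday's flask holds 209 mM of product at 25.0 h, more than the 81 mM of gas that solution can hold. If each product takes up one gas, as I assume, gas kept entering. Call the product made per hour, divided by the saturation concentration of gas, the gas turnover rate. Tuesday's last reading, with its scatter, gives:

turnover rate = product made ÷ saturation ÷ time = 0.103 /h

Its slow start, 4% at 8.00 h, hints that gas entry is the rate-limiting step. I take that as my own assumption and turn the settings by hand:

product in percent = turnover rate × saturation × time ÷ substrate charged

Time first. Spring resembles Tuesday's flask and runs to 40 h, which gives 33.4%.

Substrate next. Noon has twice spring's charge, so the same gas spreads over more substrate and the count gives 16.7%.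

Temperature last. The runs don't show it, and I assume heat leaves the count alone. For dusk the count gives 111%, beyond the whole charge, so it sets no useful ceiling there. I guess that cold chemistry holds summer and dusk down, by an amount I cannot reckon. I put summer above dusk, since it is warmer and holds more substrate. My order is spring, noon, summer, dusk, and noon over summer is a guess.

The forecast says noon > spring > summer > dusk, with 85% for noon and 2.5% for dusk, and it grants that “Temperature is a guess”. We part on noon.

The flasks give spring > noon > summer > dusk.

    substrate + partner → product, rate k1*[substrate]^1.5*[partner] (k = 0.00869 /M^1.5/min, Ea = 74.0 kJ/mol)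
    gas ⇌ partner, rate k2*(csat - [partner]) (kL = 0.00206 /min)
    crystals ⇌ product, rate k3*(cs3 - [product]) while solid is left; crystals form when [product] > cs3 (solubility = 11.0 mM, k = 0.0291 /min)
    (constants at 110 °C)

Spring holds 29.0%, more than any other flask, noon reaches 19.6%, and dusk holds 4.60%, less than any other flask. At 40.0 h the partner, the dissolved gas, stands at 0.00170 M in noon, below the 0.0224 M in spring. Noon's turnover rate comes to 0.121 /h, above Tuesday's 0.103 /h. For spring read at 15 h, the count gives 12.5%, and that flask holds 10.6%.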